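**Assumption:** the target SMILES has no stereocentres, so it is achiral and the "single enantiomer" requirement does not apply. The target is 3'-hydroxy-5,6,7,2',4',5'-hexamethoxyflavone (A ring 5,6,7-OMe; B ring 2'-OMe, 3'-OH, 4'-OMe, 5'-OMe). Only substrates, intermediates and the target are numbered; simple reagents are given by name and SMILES in each step.

## Retrosynthetic overview
1. The pyranone ring C is formed last, in one Pd-catalysed carbonylative Sonogashira/6-endo oxa-Michael annulation of an o-iodophenol (ring A), CO and a terminal aryl alkyne (ring B). This avoids the Baker–Venkataraman and chalcone-oxidation routes.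
2. Ring A fragment: 2-iodo-3,4,5-trimethoxyphenol, made by mono-iodination of commercial 3,4,5-trimethoxyphenol.
3. Ring B fragment: 3-ethynyl-2,5,6-trimethoxyphenol, built from 1,2,4-trimethoxybenzene by directed lithiation/oxidation to give the 3'-oxygen.
4. The alkyne position is then set by electronic control. Acetylating the phenol makes its para position weakly activating, so iodination goes para to an OMe instead. Sonogashira coupling with TMS-acetylene and one-pot deacetylation/desilylation follow.

## Route

**Step 1**
Reactants: 1 (1,2,4-trimethoxybenzene)
Product: 2 (2,3,6-trimethoxyphenol)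
Conditions: n-BuLi, THF, 0 °C; then B(OMe)3, −78 °C → rt; then 30% H2O2, AcOH, 0 °C (one pot)
Reagents that add atoms: H2O2 (OO) supplies the phenolic O. B(OMe)3 (COB(OC)OC) is transient and the boron is lost.
Why: The C3–H lies between two OMe groups and is the most acidic site, so directed ortho-metalation occurs there. The aryl borate is oxidised to the phenol (borylation–oxidation). No stereocentres.

**Step 2**
Reactants: 2
Product: 3 (2,3,6-trimethoxyphenyl acetate)
Conditions: Ac2O, pyridine, cat. DMAP, CH2Cl2, 0 °C → rt
Reagents that add atoms: Ac2O (CC(=O)OC(C)=O)
Why: Acetylation turns the strongly donating OH into a weakly donating OAc, which reverses the para-directing preference in the next step.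

**Step 3**
Reactants: 3
Product: 4 (3-iodo-2,5,6-trimethoxyphenyl acetate)
Conditions: NIS (1.05 equiv), cat. TFA, MeCN, 0 °C → rt, dark
Reagents that add atoms: NIS (O=C1CCC(=O)N1I)
Why: Electrophilic aromatic iodination goes to the position ortho and para to OMe groups, not to the position para to the weak OAc donor. This places I adjacent to the future 2'-OMe and makes the acetate oxygen the future 3'-O.

**Step 4**
Reactants: 4; 5 (trimethylsilylacetylene)
Product: 6 (3-(trimethylsilylethynyl)-2,5,6-trimethoxyphenyl acetate)
Conditions: PdCl2(PPh3)2 (3 mol %), CuI (5 mol %), Et3N/THF 1:1, 50 °C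
Reagents that add atoms: TMS-acetylene (C#C[Si](C)(C)C)
Why: Sonogashira coupling of the aryl iodide. The hindered aryl acetate survives the tertiary amine, and the TMS group prevents Glaser coupling.

**Step 5**
Reactants: 6
Product: 7 (3-ethynyl-2,5,6-trimethoxyphenol)
Conditions: K2CO3, MeOH, rt, 1 h, degassed; NH4Cl work-up
Reagents that add atoms: none
Why: Methanolysis removes both the aryl acetate and the C–SiMe3 group, giving the terminal alkyne with a free 3'-OH in one operation.

**Step 6**
Reactants: 8 (3,4,5-trimethoxyphenol)
Product: 9 (2-iodo-3,4,5-trimethoxyphenol)
Conditions: NIS (1.0 equiv), MeCN, 0 °C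
Reagents that add atoms: NIS (O=C1CCC(=O)N1I)
Why: The para position is blocked by OMe and the two ortho positions are equivalent, so mono-iodination is regiochemically unambiguous.

**Step 7 (key step)**
Reactants: 7; 9; carbon monoxide
Product: 10 (Agecorynin G)
Conditions: PdCl2(PPh3)2 (5 mol %), Et3N (3 equiv), CO (1 atm, balloon), DMF, 80 °C, 12 h
Reagents that add atoms: CO ([C-]#[O+]) supplies C-4 and the carbonyl oxygen.
Why: Pd(0) adds oxidatively to the aryl iodide and CO inserts to give an aroyl-Pd species. Amine-assisted copper-free alkynylation then gives the o-hydroxyaryl ynone, and phenoxide 6-endo-dig oxa-Michael addition closes ring C to the flavone (amine/PPh3 conditions favour flavone over aurone). The hindered 3'-phenol flanked by two OMe groups is a poor nucleophile and does not compete. Carbonylative Sonogashira annulation; there are no stereocentres.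

## Self-check
- **Target match:** Compound 10 has 5,6,7-(OMe)3 on ring A, and ring B carries 2'-OMe, 3'-OH, 4'-OMe, 5'-OMe with H-6'. The pyranone is a 6-membered 4-oxo ring with the B ring at C-2. This matches the target SMILES.
- **Atom balance in step 7:** 9 (C9H11IO4) + 7 (C11H12O4) + CO gives C21H22O9 + HI. This equals the target formula.
- **Functional-group survival:** Step 1 is the only step with n-BuLi, and OMe groups tolerate it. The acetate is present only in steps 2–4, where it is stable, and is removed in step 5. Only step 7 has a free phenol in the presence of Pd and CO.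
- **Stereochemistry:** No stereocentres exist in the target or any intermediate.

## Compound list
1 | 1,2,4-trimethoxybenzene | COc1ccc(OC)c(OC)c1 | starting material
2 | 2,3,6-trimethoxyphenol | COc1ccc(OC)c(O)c1OC | intermediate
3 | 2,3,6-trimethoxyphenyl acetate | CC(=O)Oc1c(OC)ccc(OC)c1OC | intermediate
4 | 3-iodo-2,5,6-trimethoxyphenyl acetate | CC(=O)Oc1c(OC)c(I)cc(OC)c1OC | intermediate
5 | trimethylsilylacetylene | C#C[Si](C)(C)C | starting material
6 | 3-(TMS-ethynyl)-2,5,6-trimethoxyphenyl acetate | CC(=O)Oc1c(OC)c(C#C[Si](C)(C)C)cc(OC)c1OC | intermediate
7 | 3-ethynyl-2,5,6-trimethoxyphenol | C#Cc1cc(OC)c(OC)c(O)c1OC | intermediate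
8 | 3,4,5-trimethoxyphenol | COc1cc(O)cc(OC)c1OC | starting material
9 | 2-iodo-3,4,5-trimethoxyphenol | COc1cc(O)c(I)c(OC)c1OC | intermediate
10 | Agecorynin G | COc1cc(-c2cc(=O)c3c(OC)c(OC)c(OC)cc3o2)c(OC)c(O)c1OC | target

**Total steps:** 7 (5 steps for ring B, 1 for ring A, 1 convergent key step).
**Longest linear sequence:** 6 steps (1 → 2 → 3 → 4 → 5 → 10 via step 7).

## Three steps most likely to fail
1. **Step 7 (annulation).** The free 3'-phenol, the hindered 2'-OMe alkyne and the 5-OMe-hindered iodide could give aurone, acyl transfer or low conversion. Fallback: protect the alkyne's 3'-OH as its benzyl ether (BnBr, K2CO3, on 7), run the same annulation, then remove Bn by H2, Pd/C in EtOAc.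
2. **Step 3 (regioselective iodination).** The C3/C4 selectivity rests on the weak donor ability of OAc and may give an isomer mixture. Fallback: reverse the order. Brominate 1,2,4-trimethoxybenzene at C5, couple it with TIPS-acetylene, lithiate C3 with s-BuLi/TMEDA, oxidise via the borate, and remove TIPS with TBAF. This gives 7 by a regiodefined route.
3. **Step 1 (lithiation/oxidation).** C3 versus C6 lithiation selectivity, and over-oxidation of the electron-rich phenol to a quinone, are both concerns. Fallback: make 2,3,6-trimethoxybenzaldehyde by ortho-formylation under the same lithiation, then convert it to phenol 2 by Dakin oxidation or Baeyer–Villiger/formate hydrolysis, which allows a milder, more controllable oxidation.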